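**Retrosynthetic overview**

1. C2–C1' (ring C to ring B) is cut last: a rhodium-catalysed asymmetric 1,4-addition of a ring B arylboronic acid to the fully substituted 8-alkylchromone. The enabling feature is that, with ring C at the chromone oxidation level, C2 is the β-carbon of the O1–C2=C3–C4=O vinylogous ester, while C1' of the resorcinol ring B (ortho to O2', para to O4') can carry boron. One operation makes the bond, the (2S) centre and the chromanone level of ring C.
2. C8–C1'' (ring A to side chain) is cut next: Negishi sp3–sp2 coupling of an 8-iodochromone with the primary alkylzinc of the side chain.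
3. The side chain comes from the chiral pool, (4R)-limonene oxide: cleavage of the C1–C2 ring bond, methylenation of the C1 ketone, and loss of C2 by decarboxylative iodination. C4 of limonene becomes C2''(R).
4. Ring order: no ring is built. Rings A and C arrive fused in 5,7-dihydroxychromone, ring B in 4-bromoresorcinol, and ring C only changes oxidation level in the key step.
5. Four silyl ethers are carried and removed together by buffered fluoride, because acid would isomerise or cyclise the two 1,1-disubstituted alkenes and base would open ring C.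

Key step: step 10

Assumption: (+)-limonene 1,2-oxide is used as the commercial cis/trans mixture; both epoxides give the same keto aldehyde, so only the (4R) centre is specified.
Assumption: the (S)-configured biaryl diphosphine is taken to deliver the aryl group to the face of C2 that gives (2S), by analogy with (S)-biaryl diphosphine–rhodium additions to cyclohex-2-enone; if a trial on the unsubstituted chromone shows the opposite sense, the (R)-ligand is used and nothing else changes.

**Route**

Step 1
Reactants: 1 (+)-limonene 1,2-oxide, (4R), cis/trans mixture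
Product: 3 (3R)-6-oxo-3-(prop-1-en-2-yl)heptanal, via limonene-1,2-diol 2 (not isolated)
Conditions: H5IO6 (1.2 equiv), THF/H2O, 0 °C → rt
Reagents that add atoms: water, O
Why: Acid-catalysed hydrolysis of the epoxide and Malaprade cleavage of the resulting vicinal diol open the ring between C1 and C2, the isolated isopropenyl group is inert to periodate, and the limonene C4 centre is untouched.

Step 2
Reactants: 3 (3R)-6-oxo-3-(prop-1-en-2-yl)heptanal
Product: 4 (3R)-6-oxo-3-(prop-1-en-2-yl)heptanoic acid
Conditions: NaClO2, NaH2PO4, 2-methylbut-2-ene (excess), t-BuOH/H2O, 0 °C → rt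
Reagents that add atoms: sodium chlorite, [Na+].[O-]Cl=O
Why: Pinnick oxidation should convert the aldehyde to the acid in the presence of the ketone and the 1,1-disubstituted alkene, the hypochlorous acid by-product being consumed by the scavenger alkene.

Step 3
Reactants: 4 (3R)-6-oxo-3-(prop-1-en-2-yl)heptanoic acid
Product: 5 (3R)-6-methyl-3-(prop-1-en-2-yl)hept-6-enoic acid
Conditions: Ph3PCH3Br (3.0 equiv), KOtBu (3.0 equiv), THF, 0 °C → rt; cold aqueous citric acid (pH 4) work-up
Reagents that add atoms: methyltriphenylphosphonium bromide, C[P+](c1ccccc1)(c1ccccc1)c1ccccc1.[Br-]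
Why: Wittig methylenation of the methyl ketone should proceed on the carboxylate salt, which is inert to the non-stabilised ylide, and the stereocentre (β to the carboxyl, not enolisable) is preserved.

Step 4
Reactants: 5 (3R)-6-methyl-3-(prop-1-en-2-yl)hept-6-enoic acid
Product: 7 (3S)-3-(iodomethyl)-2,6-dimethylhepta-1,6-diene, via Barton ester 6 (not isolated)
Conditions: N-hydroxypyridine-2-thione, DCC, DMAP (cat.), CH2Cl2, 0 °C → rt, dark; filter; then CHI3 (3 equiv), benzene, tungsten lamp, rt
Reagents that add atoms: iodoform, IC(I)I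
Why: Barton decarboxylative iodination: the thiohydroxamate ester fragments under visible light to a primary radical that should abstract iodine from excess iodoform much faster than it can close in 5-exo or 3-exo fashion onto the disubstituted alkenes, so the stereocentre is untouched (the descriptor changes from R to S only through the change in substituent priorities).

Step 5
Reactants: 8 5,7-dihydroxy-4H-chromen-4-one
Product: 9 5,7-bis[(tert-butyldimethylsilyl)oxy]-4H-chromen-4-one
Conditions: TBSOTf (2.6 equiv), 2,6-lutidine (4 equiv), CH2Cl2, 0 °C → rt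
Reagents that add atoms: tert-butyldimethylsilyl trifluoromethanesulfonate, CC(C)(C)[Si](C)(C)OS(=O)(=O)C(F)(F)F
Why: Silyl triflate with a hindered pyridine base should silylate both the free 7-hydroxyl and the hydrogen-bonded 5-hydroxyl (standard phenol silylation), giving ethers that are inert to organozinc reagents and fluoride-labile.

Step 6
Reactants: 9 5,7-bis[(tert-butyldimethylsilyl)oxy]-4H-chromen-4-one
Product: 10 8-iodo-5,7-bis[(tert-butyldimethylsilyl)oxy]-4H-chromen-4-one
Conditions: NIS (1.05 equiv), DMF, 0 °C → rt, dark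
Reagents that add atoms: N-iodosuccinimide, O=C1CCC(=O)N1I
Why: Electrophilic aromatic iodination of ring A should occur at C8 (para to O5, ortho to O7 and O1), which is far less hindered than C6 between two silyloxy groups and more nucleophilic than C3 of the vinylogous ester, in line with the C8 selectivity known for 5,7-di-O-alkylated chromones and flavones.

Step 7
Reactants: 7 (3S)-3-(iodomethyl)-2,6-dimethylhepta-1,6-diene; 10 8-iodo-5,7-bis[(tert-butyldimethylsilyl)oxy]-4H-chromen-4-one
Product: 13 5,7-bis[(tert-butyldimethylsilyl)oxy]-8-[(2R)-5-methyl-2-(prop-1-en-2-yl)hex-5-en-1-yl]-4H-chromen-4-one, via alkyllithium 11 (not isolated), via alkylzinc chloride 12 (not isolated)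
Conditions: 7 (1.3 equiv), t-BuLi (2.1 equiv per 7), Et2O/pentane, −78 °C; ZnCl2 (1.2 equiv per 7) in THF, −78 °C → rt; then 10, Pd(OAc)2 (4 mol%), SPhos (8 mol%), THF, rt → 40 °C
Reagents that add atoms: none
Why: Negishi sp3–sp2 coupling: iodine–lithium exchange at −78 °C (no carbolithiation at this temperature) and transmetallation give a primary alkylzinc that tolerates the chromone carbonyl, and the dialkylbiarylphosphine–palladium catalyst should couple it with the flanked aryl iodide faster than β-hydride elimination; the stereocentre is not at the metal-bearing carbon and is retained.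

Step 8
Reactants: 14 4-bromobenzene-1,3-diol
Product: 15 [(4-bromo-1,3-phenylene)bis(oxy)]bis(tert-butyldimethylsilane)
Conditions: TBSCl (2.4 equiv), imidazole (5 equiv), DMF, rt
Reagents that add atoms: tert-butyldimethylsilyl chloride, CC(C)(C)[Si](C)(C)Cl
Why: Standard imidazole-mediated silylation of both phenols; the aryl bromide is untouched.

Step 9
Reactants: 15 [(4-bromo-1,3-phenylene)bis(oxy)]bis(tert-butyldimethylsilane)
Product: 18 {2,4-bis[(tert-butyldimethylsilyl)oxy]phenyl}boronic acid, via aryllithium 16 (not isolated), via lithium aryltriisopropoxyborate 17 (not isolated)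
Conditions: B(OiPr)3 (1.5 equiv) present, n-BuLi (1.1 equiv), THF/toluene, −78 °C (in situ quench); aqueous NH4Cl, 0 °C
Reagents that add atoms: triisopropyl borate, CC(C)OB(OC(C)C)OC(C)C; water, O
Why: Bromine–lithium exchange with the borate already present (lithiation–borylation) should trap the aryllithium before anionic oxygen-to-carbon silyl migration can occur, and near-neutral hydrolysis releases the boronic acid.

Step 10
Reactants: 13 5,7-bis[(tert-butyldimethylsilyl)oxy]-8-[(2R)-5-methyl-2-(prop-1-en-2-yl)hex-5-en-1-yl]-4H-chromen-4-one; 18 {2,4-bis[(tert-butyldimethylsilyl)oxy]phenyl}boronic acid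
Product: 19 (2S)-2-{2,4-bis[(tert-butyldimethylsilyl)oxy]phenyl}-5,7-bis[(tert-butyldimethylsilyl)oxy]-8-[(2R)-5-methyl-2-(prop-1-en-2-yl)hex-5-en-1-yl]-2,3-dihydro-4H-chromen-4-one
Conditions: 18 (3.0 equiv, in three portions), [Rh(OH)(cod)]2 (2.5 mol%), (S)-MeO-F12-BIPHEP [(S)-2,2'-bis[bis(3,4,5-trifluorophenyl)phosphino]-6,6'-dimethoxy-1,1'-biphenyl] (5.5 mol%), toluene/H2O (10:1), 40 °C
Reagents that add atoms: none
Why: Hayashi–Miyaura-type asymmetric 1,4-addition: boron-to-rhodium transfer from 18 to the hydroxorhodium–diphosphine complex gives an arylrhodium species, the C2=C3 bond of 13 inserts into the Rh–aryl bond so that C1' of ring B becomes bonded to C2, and water protonates the resulting oxa-π-allylrhodium enolate to the chroman-4-one and regenerates Rh–OH. The closest known reaction type is the rhodium/chiral diphosphine-catalysed enantioselective conjugate addition of arylboronic acids to chromones giving 2-arylchroman-4-ones. No ring is closed: ring C is carried in from the chromone and only drops to the chromanone oxidation level as C2 becomes sp3. The new C2 centre is set by the C2-symmetric (S)-diphosphine, which shields one enantioface of the coordinated C2=C3 bond in the enantio-determining carborhodation; the remote C2'' centre has no say, so the (2S,2''R) diastereomer should form under catalyst control. The step needs enone-over-alkene chemoselectivity (arylrhodium does not insert unactivated 1,1-disubstituted alkenes), 1,4- over 1,2-addition (C2 is unsubstituted while C4=O is shielded by the peri 5-silyloxy group), enolate protonation ahead of β-aryloxide elimination that would open ring C (water co-solvent), and transmetallation ahead of protodeboronation (base-free mild conditions allowed by the electron-poor ligand, excess 18); silyl capping of all four phenols prevents phenoxide formation that would deactivate the vinylogous ester.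

Step 11
Reactants: 19 (2S)-2-{2,4-bis[(tert-butyldimethylsilyl)oxy]phenyl}-5,7-bis[(tert-butyldimethylsilyl)oxy]-8-[(2R)-5-methyl-2-(prop-1-en-2-yl)hex-5-en-1-yl]-2,3-dihydro-4H-chromen-4-one
Product: 20 remangiflavanone B, (2S)-2-(2,4-dihydroxyphenyl)-5,7-dihydroxy-8-[(2R)-5-methyl-2-(prop-1-en-2-yl)hex-5-en-1-yl]-2,3-dihydro-4H-chromen-4-one
Conditions: TBAF (6 equiv), AcOH (7 equiv), THF, 0 °C → rt; pH 5 buffer work-up
Reagents that add atoms: none
Why: Fluoride-mediated cleavage of the four aryl silyl ethers under acetic acid buffering keeps the medium free of phenoxide and of strong acid, so neither retro-oxa-Michael opening of ring C (loss of C2 integrity, 6-/8-alkyl scrambling) nor protonation of the two 1,1-disubstituted alkenes should occur.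

**Compound list**

1 | (+)-limonene 1,2-oxide, (4R), cis/trans mixture | CC12OC1C[C@@H](CC2)C(=C)C | starting material
2 | (4R)-1-methyl-4-(prop-1-en-2-yl)cyclohexane-1,2-diol (limonene-1,2-diol) | CC1(O)C(O)C[C@@H](CC1)C(=C)C | intermediate
3 | (3R)-6-oxo-3-(prop-1-en-2-yl)heptanal | O=CC[C@@H](CCC(C)=O)C(=C)C | intermediate
4 | (3R)-6-oxo-3-(prop-1-en-2-yl)heptanoic acid | OC(=O)C[C@@H](CCC(C)=O)C(=C)C | intermediate
5 | (3R)-6-methyl-3-(prop-1-en-2-yl)hept-6-enoic acid | OC(=O)C[C@@H](CCC(C)=C)C(=C)C | intermediate
6 | 2-thioxopyridin-1(2H)-yl (3R)-6-methyl-3-(prop-1-en-2-yl)hept-6-enoate (Barton ester) | S=c1ccccn1OC(=O)C[C@@H](CCC(C)=C)C(=C)C | intermediate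
7 | (3S)-3-(iodomethyl)-2,6-dimethylhepta-1,6-diene | IC[C@@H](CCC(C)=C)C(=C)C | intermediate
8 | 5,7-dihydroxy-4H-chromen-4-one | O=c1ccoc2cc(O)cc(O)c12 | starting material
9 | 5,7-bis[(tert-butyldimethylsilyl)oxy]-4H-chromen-4-one | O=c1ccoc2cc(O[Si](C)(C)C(C)(C)C)cc(O[Si](C)(C)C(C)(C)C)c12 | intermediate
10 | 8-iodo-5,7-bis[(tert-butyldimethylsilyl)oxy]-4H-chromen-4-one | O=c1ccoc2c(I)c(O[Si](C)(C)C(C)(C)C)cc(O[Si](C)(C)C(C)(C)C)c12 | intermediate
11 | [(2S)-5-methyl-2-(prop-1-en-2-yl)hex-5-en-1-yl]lithium | [Li]C[C@@H](CCC(C)=C)C(=C)C | intermediate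
12 | chloro[(2S)-5-methyl-2-(prop-1-en-2-yl)hex-5-en-1-yl]zinc | Cl[Zn]C[C@@H](CCC(C)=C)C(=C)C | intermediate
13 | 5,7-bis[(tert-butyldimethylsilyl)oxy]-8-[(2R)-5-methyl-2-(prop-1-en-2-yl)hex-5-en-1-yl]-4H-chromen-4-one | C=C(C)CC[C@H](Cc1c(O[Si](C)(C)C(C)(C)C)cc(O[Si](C)(C)C(C)(C)C)c2c(=O)ccoc12)C(=C)C | intermediate
14 | 4-bromobenzene-1,3-diol | Oc1ccc(Br)c(O)c1 | starting material
15 | [(4-bromo-1,3-phenylene)bis(oxy)]bis(tert-butyldimethylsilane) | CC(C)(C)[Si](C)(C)Oc1ccc(Br)c(O[Si](C)(C)C(C)(C)C)c1 | intermediate
16 | {2,4-bis[(tert-butyldimethylsilyl)oxy]phenyl}lithium | [Li]c1ccc(O[Si](C)(C)C(C)(C)C)cc1O[Si](C)(C)C(C)(C)C | intermediate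
17 | lithium {2,4-bis[(tert-butyldimethylsilyl)oxy]phenyl}tri(propan-2-yloxy)borate | [Li+].CC(C)O[B-](OC(C)C)(OC(C)C)c1ccc(O[Si](C)(C)C(C)(C)C)cc1O[Si](C)(C)C(C)(C)C | intermediate
18 | {2,4-bis[(tert-butyldimethylsilyl)oxy]phenyl}boronic acid | OB(O)c1ccc(O[Si](C)(C)C(C)(C)C)cc1O[Si](C)(C)C(C)(C)C | intermediate
19 | (2S)-2-{2,4-bis[(tert-butyldimethylsilyl)oxy]phenyl}-5,7-bis[(tert-butyldimethylsilyl)oxy]-8-[(2R)-5-methyl-2-(prop-1-en-2-yl)hex-5-en-1-yl]-2,3-dihydro-4H-chromen-4-one | C=C(C)CC[C@H](Cc1c(O[Si](C)(C)C(C)(C)C)cc(O[Si](C)(C)C(C)(C)C)c2c1O[C@H](c1ccc(O[Si](C)(C)C(C)(C)C)cc1O[Si](C)(C)C(C)(C)C)CC2=O)C(=C)C | intermediate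
20 | remangiflavanone B | C=C(C)CC[C@H](Cc1c(O)cc(O)c2c1O[C@H](c1ccc(O)cc1O)CC2=O)C(=C)C | target

**Step count and risks**

Total steps: 11. Longest linear sequence: 7 steps (steps 1, 2, 3, 4, 7, 10, 11).

Step 10 is the most likely to fail. Boron-to-rhodium transfer and insertion may be slow for the ortho-silyloxy aryl group, so that protodeboronation consumes 18. β-Aryloxide elimination from the rhodium enolate may open ring C, or facial selectivity may be poor. The fallback gives up catalyst control and sets out from 13 and 15. Bromine–magnesium exchange on 15 (i-PrMgCl·LiCl, THF, 0 °C) would give the aryl Grignard reagent chloro{2,4-bis[(tert-butyldimethylsilyl)oxy]phenyl}magnesium F1. Its copper-catalysed conjugate addition to 13 (CuBr·SMe2 10 mol%, TMSCl, THF, −78 → −30 °C) would give the 4-(trimethylsilyloxy)-2H-chromene silyl enol ether F2 as a mixture at C2. Mild hydrolysis (aqueous citrate, pH 5) would give 19 together with its (2R) epimer F3, since the remote side-chain centre exerts no control. The two are separated by preparative HPLC on a chiral stationary phase, and the route is rejoined at 19.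

Step 7 is the second risk. Oxidative addition into the doubly flanked C8–I bond may be slow, and β-hydride elimination from the alkylpalladium intermediate may then dominate. The iodine–lithium exchange may also be incomplete. The fallback avoids any preformed organometallic and sets out from acid 5 and iodide 10. Acid 5 is converted (N-hydroxyphthalimide, N,N'-diisopropylcarbodiimide, DMAP, CH2Cl2) into the redox-active ester 1,3-dioxoisoindolin-2-yl (3R)-6-methyl-3-(prop-1-en-2-yl)hept-6-enoate F4. F4 is joined to 10 by nickel-catalysed reductive decarboxylative arylation (NiBr2(dme) 20 mol%, 4,4'-di-tert-butyl-2,2'-bipyridine 20 mol%, Zn, DMA, rt). The high nickel loading is chosen so that capture of the primary radical competes with its 5-exo closure. The route is rejoined at 13.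

Step 9 is the third risk. The ortho-lithiated silyl ether may undergo anionic oxygen-to-carbon silyl migration, and the electron-rich boronic acid may protodeboronate during work-up. The fallback replaces organolithium chemistry by Miyaura borylation and sets out from 15. Treatment with B2pin2, PdCl2(dppf) and KOAc (1,4-dioxane, 85 °C; zerovalent palladium cycle) would give 2-{2,4-bis[(tert-butyldimethylsilyl)oxy]phenyl}-4,4,5,5-tetramethyl-1,3,2-dioxaborolane F5. F5 is used in place of 18 under the step 10 conditions with added aqueous K3PO4 to promote boron-to-rhodium transfer, and the route is rejoined at 19.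

Further compounds
F1 | step 10 | chloro{2,4-bis[(tert-butyldimethylsilyl)oxy]phenyl}magnesium (lithium chloride complex) | Cl[Mg]c1ccc(O[Si](C)(C)C(C)(C)C)cc1O[Si](C)(C)C(C)(C)C
F2 | step 10 | 2-{2,4-bis[(tert-butyldimethylsilyl)oxy]phenyl}-5,7-bis[(tert-butyldimethylsilyl)oxy]-8-[(2R)-5-methyl-2-(prop-1-en-2-yl)hex-5-en-1-yl]-4-[(trimethylsilyl)oxy]-2H-chromene, mixture at C2 | C=C(C)CC[C@H](Cc1c(O[Si](C)(C)C(C)(C)C)cc(O[Si](C)(C)C(C)(C)C)c2c1OC(c1ccc(O[Si](C)(C)C(C)(C)C)cc1O[Si](C)(C)C(C)(C)C)C=C2O[Si](C)(C)C)C(=C)C
F3 | step 10 | (2R)-2-{2,4-bis[(tert-butyldimethylsilyl)oxy]phenyl}-5,7-bis[(tert-butyldimethylsilyl)oxy]-8-[(2R)-5-methyl-2-(prop-1-en-2-yl)hex-5-en-1-yl]-2,3-dihydro-4H-chromen-4-one | C=C(C)CC[C@H](Cc1c(O[Si](C)(C)C(C)(C)C)cc(O[Si](C)(C)C(C)(C)C)c2c1O[C@@H](c1ccc(O[Si](C)(C)C(C)(C)C)cc1O[Si](C)(C)C(C)(C)C)CC2=O)C(=C)C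
F4 | step 7 | 1,3-dioxoisoindolin-2-yl (3R)-6-methyl-3-(prop-1-en-2-yl)hept-6-enoate | O=C(C[C@@H](CCC(C)=C)C(=C)C)ON1C(=O)c2ccccc2C1=O
F5 | step 9 | 2-{2,4-bis[(tert-butyldimethylsilyl)oxy]phenyl}-4,4,5,5-tetramethyl-1,3,2-dioxaborolane | CC1(C)OB(OC1(C)C)c1ccc(O[Si](C)(C)C(C)(C)C)cc1O[Si](C)(C)C(C)(C)C
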